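**Retrosynthetic overview**

1. The oxetane acetal and the secondary bromide are disconnected together (C–O and C–Br): anti bromoetherification of a bromodiene lactol by its own hemiacetal hydroxyl, as in the presumed biosynthesis. The vinyl bromide goes back to a ring ketone.
2. The cyclohexene ring is then cut at two bonds, gem-dimethyl carbon–CBr carbon and spiro carbon–C(CH3)(O) carbon: a cationic [4+2] between a tetrahydrofuran-derived 3-isopropylidene oxocarbenium ion and 2-bromo-5-methylfuran. The bridging oxygen and the bromine of the adduct are then spent in a radical ring opening that delivers the ring ketone.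
3. Enabling feature: in the cyclohexene ring the spiro carbon and the gem-dimethyl carbon are adjacent, and the spiro carbon also carries the acetal carbon of the tetrahydrofuran ring. This is the retron of an alkylidene oxocarbenium dienophile. The other four ring carbons, CBr=CH–CHBr–C(CH3)(O), lie at the oxidation level of a 2,5-disubstituted furan.
4. Ring order: tetrahydrofuran (chiral lactone, CBS reduction) → cyclohexene (key step) → oxetane (last step). The lactone stereocentre controls the spiro centre, which controls the remaining three.

Key step: step 6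

Assumption: the acetal (or lactol) carbon is carried as an anomer mixture from 10 to 16 and the exo/endo relation in 13 is left open, because these elements are planarised or re-formed before the target is reached; the SMILES leave them unspecified. Compounds 1, 2, 6 and 11 are taken as commercial.

**Route**

Step 1
Reactants: 1 methyl 4-chloro-4-oxobutanoate; 2 isopropenylmagnesium bromide
Product: 3 methyl 5-methyl-4-oxohex-5-enoate
Conditions: 2 (1.0 equiv, slow addition), CuI (5 mol %), THF, −40 °C
Reagents that add atoms: none
Why: Copper-catalysed acylation of the Grignard reagent by the acid chloride (ketone synthesis) is much faster than attack on the methyl ester or on the product ketone at −40 °C with slow addition, so it should stop at the enone; no stereocentre is formed.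

Step 2
Reactants: 3 methyl 5-methyl-4-oxohex-5-enoate
Product: 5 (5R)-5-(prop-1-en-2-yl)oxolan-2-one, via hydroxy ester 4 (not isolated)
Conditions: (S)-2-methyl-CBS-oxazaborolidine (10 mol %), catecholborane, toluene, −78 °C; then TsOH (cat.), CH2Cl2, rt
Reagents that add atoms: none
Why: CBS reduction: the oxazaborolidine–borane complex differentiates the isopropenyl (large) from the CH2CH2 (small) flank of the ketone and should give the (R)-allylic alcohol 4, the only stereocentre set by reagent control, while catecholborane at −78 °C spares the 1,1-disubstituted alkene, and acid then closes the γ-lactone with retention.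

Step 3
Reactants: 5 (5R)-5-(prop-1-en-2-yl)oxolan-2-one; 6 acetone
Product: 7 (5R)-3-(2-hydroxypropan-2-yl)-5-(prop-1-en-2-yl)oxolan-2-one
Conditions: LiN(iPr)2 (LDA), THF, −78 °C; then 6; AcOH quench
Reagents that add atoms: none
Why: Aldol addition of the lithium lactone enolate to acetone; the new C3 stereocentre is inconsequential (removed in step 4) and C5 is not enolisable.

Step 4
Reactants: 7 (5R)-3-(2-hydroxypropan-2-yl)-5-(prop-1-en-2-yl)oxolan-2-one
Product: 8 (5R)-3-(propan-2-ylidene)-5-(prop-1-en-2-yl)oxolan-2-one
Conditions: MsCl, Et3N, DMAP (cat.), CH2Cl2, 0 → 40 °C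
Reagents that add atoms: none
Why: Dehydration of the β-hydroxy lactone through its mesylate (E1cB elimination) should give the conjugated, tetrasubstituted exocyclic alkene, the only elimination mode that uses the acidic α-hydrogen; no stereocentre is formed.

Step 5
Reactants: 8 (5R)-3-(propan-2-ylidene)-5-(prop-1-en-2-yl)oxolan-2-one
Product: 10 (5R)-2-methoxy-3-(propan-2-ylidene)-5-(prop-1-en-2-yl)oxolane, via lactol 9 (not isolated)
Conditions: iBu2AlH (DIBAL-H), CH2Cl2, −78 °C; aq. KNaC4H4O6 work-up; then MeOH, PPTS, rt
Reagents that add atoms: methanol, CO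
Why: 1,2-Reduction of the unsaturated lactone by iBu2AlH at −78 °C stops at the aluminium hemiacetal (lactol), and acid-catalysed acetalisation with methanol through the allylically stabilised oxocarbenium ion gives the methyl acetal, whose acetal carbon is formed as an anomer mixture on purpose.

Step 6
Reactants: 10 (5R)-2-methoxy-3-(propan-2-ylidene)-5-(prop-1-en-2-yl)oxolane; 11 2-bromo-5-methylfuran
Product: 13 4-bromo-2′-methoxy-1,3,3-trimethyl-5′-(prop-1-en-2-yl)spiro[7-oxabicyclo[2.2.1]hept-5-ene-2,3′-oxolane], via oxocarbenium triflate 12 (not isolated)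
Conditions: 11 (5 equiv), TMSOTf (0.2 equiv), 2,6-di-tert-butyl-4-methylpyridine, CH2Cl2, −78 °C; Et3N quench at −78 °C, cold work-up, used at once
Reagents that add atoms: none
Why: Proposed new method: TMSOTf ionises the allylic acetal 10 to the 3-isopropylidene oxocarbenium ion 12, whose tertiary allyl-cation terminus is attacked by the bromine-bearing α-carbon of 11, and the enol ether carbon thereby unmasked closes onto the methyl-substituted 2H-furanium carbon (Prins-type) before methoxide returns to the acetal carbon; the closest known reaction type is the ionic Diels–Alder reaction of vinyl oxocarbenium ions from unsaturated acetals with 1,3-dienes, which tolerates fully substituted dienophile carbons but has not been shown with a 2,5-disubstituted furan. The six-membered carbocycle is closed in a stepwise cationic [4+2] mode (intermolecular C–C bond first, then six-ring closure of enol ether onto oxocarbenium) and appears as a 7-oxabicyclo[2.2.1]heptene whose oxygen bridge comes from the furan. The new spiro stereocentre is set by the existing C5 stereocentre of the tetrahydrofuran ring, the furan carbon adding to the ring face anti to the isopropenyl group; the two bridgeheads follow from the cis geometry of the furan and, like the exo/endo relation and the acetal carbon, are inconsequential because they are planarised or re-formed later. The step needs regioselectivity (C–Br carbon to the gem-dimethyl carbon) and chemoselectivity over Friedel–Crafts substitution: attack through the bromine-bearing carbon leaves the charge on the better stabilised methyl-substituted oxocarbenium carbon, and bromine and methyl block re-aromatisation by proton loss, so that ring closure is the only productive exit from the reversible first addition. Because furan cycloadditions are reversible, excess 11, −78 °C and a basic quench are used and 13 is carried on at once into the irreversible step 7.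

Step 7
Reactants: 13 4-bromo-2′-methoxy-1,3,3-trimethyl-5′-(prop-1-en-2-yl)spiro[7-oxabicyclo[2.2.1]hept-5-ene-2,3′-oxolane]
Product: 14 (3R,5R)-1-methoxy-6,6,10-trimethyl-3-(prop-1-en-2-yl)-2-oxaspiro[4.5]dec-9-en-7-one
Conditions: Bu3SnH, Et3B (cat.), air, toluene, −40 → 0 °C
Reagents that add atoms: none
Why: Tin hydride radical dehalogenation with β-fragmentation: bromine abstraction gives a bridgehead α-alkoxyalkyl radical whose C–O β-scission (tertiary allylic radical, strain release, C=O formation) opens the oxygen bridge irreversibly, and hydrogen transfer to the oxo-allyl radical next to the carbonyl gives the β,γ-enone (its conjugated isomer would converge in step 8); no stereocentre is formed and the spiro centre is untouched.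

Step 8
Reactants: 14 (3R,5R)-1-methoxy-6,6,10-trimethyl-3-(prop-1-en-2-yl)-2-oxaspiro[4.5]dec-9-en-7-one
Product: 15 (3R,5R)-7-bromo-1-methoxy-6,6,10-trimethyl-3-(prop-1-en-2-yl)-2-oxaspiro[4.5]deca-7,9-diene
Conditions: P(OPh)3, Br2, Et3N, CH2Cl2, −60 °C → rt
Reagents that add atoms: bromine, BrBr
Why: Ketone-to-vinyl bromide conversion with the triphenyl phosphite–bromine reagent: the bromo(phosphonio-oxy) adduct of the ketone loses triphenyl phosphate and one of the only α-hydrogens (the ring CH2, the other α-carbon being the gem-dimethyl carbon), which gives a single regioisomer, the conjugated 2-bromo-1,3-diene; no stereocentre is formed.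

Step 9
Reactants: 15 (3R,5R)-7-bromo-1-methoxy-6,6,10-trimethyl-3-(prop-1-en-2-yl)-2-oxaspiro[4.5]deca-7,9-diene
Product: 16 (3R,5R)-7-bromo-6,6,10-trimethyl-3-(prop-1-en-2-yl)-2-oxaspiro[4.5]deca-7,9-dien-1-ol
Conditions: PPTS, acetone/H2O, 40 °C
Reagents that add atoms: water, O
Why: Mild acid hydrolysis of the methyl acetal (acetal exchange with water) frees the lactol without touching the bromodiene or the isopropenyl group; the lactol carbon is an equilibrating anomer mixture.

Step 10
Reactants: 16 (3R,5R)-7-bromo-6,6,10-trimethyl-3-(prop-1-en-2-yl)-2-oxaspiro[4.5]deca-7,9-dien-1-ol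
Product: 17 CNP0141320.1 (target)
Conditions: NBS, NaHCO3, MeCN, −30 °C
Reagents that add atoms: N-bromosuccinimide, O=C1CCC(=O)N1Br
Why: Bromoetherification modelled on the presumed biosynthesis: NBS should attack the electron-richer trisubstituted C(CH3)=CH bond at CH (not the bromine-bearing alkene) while the hemiacetal hydroxyl adds to the tertiary carbon in Markovnikov, 4-exo fashion, which closes the oxetane and sets the last three stereocentres, because the hydroxyl can only reach the ring face that carries the acetal carbon (this fixes the C–O centre and, through the cis-fused oxetane, the acetal centre, only one equilibrating lactol anomer being able to close) and anti addition places bromine trans to the new C–O bond.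

**Compound list**

1 | methyl 4-chloro-4-oxobutanoate | COC(=O)CCC(=O)Cl | starting material
2 | isopropenylmagnesium bromide | C=C(C)[Mg]Br | starting material
3 | methyl 5-methyl-4-oxohex-5-enoate | COC(=O)CCC(=O)C(C)=C | intermediate
4 | methyl (4R)-4-hydroxy-5-methylhex-5-enoate | COC(=O)CC[C@@H](O)C(C)=C | intermediate
5 | (5R)-5-(prop-1-en-2-yl)oxolan-2-one | C=C(C)[C@H]1CCC(=O)O1 | intermediate
6 | acetone | CC(C)=O | starting material
7 | (5R)-3-(2-hydroxypropan-2-yl)-5-(prop-1-en-2-yl)oxolan-2-one (C3 epimers) | C=C(C)[C@H]1CC(C(C)(C)O)C(=O)O1 | intermediate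
8 | (5R)-3-(propan-2-ylidene)-5-(prop-1-en-2-yl)oxolan-2-one | C=C(C)[C@H]1CC(=C(C)C)C(=O)O1 | intermediate
9 | (5R)-3-(propan-2-ylidene)-5-(prop-1-en-2-yl)oxolan-2-ol (anomers) | C=C(C)[C@H]1CC(=C(C)C)C(O)O1 | intermediate
10 | (5R)-2-methoxy-3-(propan-2-ylidene)-5-(prop-1-en-2-yl)oxolane (anomers) | C=C(C)[C@H]1CC(=C(C)C)C(OC)O1 | intermediate
11 | 2-bromo-5-methylfuran | Cc1ccc(Br)o1 | starting material
12 | (5R)-3-(propan-2-ylidene)-5-(prop-1-en-2-yl)-4,5-dihydro-3H-furan-1-ium trifluoromethanesulfonate | C=C(C)[C@H]1CC(=C(C)C)C=[O+]1.[O-]S(=O)(=O)C(F)(F)F | intermediate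
13 | 4-bromo-2′-methoxy-1,3,3-trimethyl-5′-(prop-1-en-2-yl)spiro[7-oxabicyclo[2.2.1]hept-5-ene-2,3′-oxolane] (5′R; the methyl-bearing bridgehead is anti to the isopropenyl group across the oxolane ring; exo/endo and acetal carbon open) | C=C(C)[C@H]1C[C@@]2(C(OC)O1)C3(C)OC(Br)(C=C3)C2(C)C | intermediate
14 | (3R,5R)-1-methoxy-6,6,10-trimethyl-3-(prop-1-en-2-yl)-2-oxaspiro[4.5]dec-9-en-7-one (C1 anomers) | C=C(C)[C@H]1C[C@@]2(C(OC)O1)C(C)=CCC(=O)C2(C)C | intermediate
15 | (3R,5R)-7-bromo-1-methoxy-6,6,10-trimethyl-3-(prop-1-en-2-yl)-2-oxaspiro[4.5]deca-7,9-diene (C1 anomers) | C=C(C)[C@H]1C[C@@]2(C(OC)O1)C(C)=CC=C(Br)C2(C)C | intermediate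
16 | (3R,5R)-7-bromo-6,6,10-trimethyl-3-(prop-1-en-2-yl)-2-oxaspiro[4.5]deca-7,9-dien-1-ol (C1 anomers) | C=C(C)[C@H]1C[C@@]2(C(O)O1)C(C)=CC=C(Br)C2(C)C | intermediate
17 | CNP0141320.1 | C=C(C)[C@H]1C[C@@]23[C@@H](O1)O[C@]2(C)[C@@H](Br)C=C(Br)C3(C)C | target

**Count and risks**

Total step count: 10. Longest linear sequence: 10 steps (from 1; 2, 6 and 11 are commercial).

Steps most likely to fail:

1. Step 6 (proposed new method). The cycloaddition may stall because the furan addition is reversible, or be diverted by Friedel–Crafts substitution at a furan β-position or by capture of the cation at the acetal carbon; facial selectivity at the spiro centre may also be modest. Fallback with known chemistry: setting out from 10, the ionic Diels–Alder reaction with the non-aromatic hydrocarbon diene (E)-penta-1,3-diene (TfOH cat., CH2Cl2, −78 °C) should form the same two ring bonds irreversibly, the CH2 terminus bonding to the gem-dimethyl carbon, and give the spiro cyclohexene F1. Allylic oxidation of its only allylic methylene (CrO3, 3,5-dimethylpyrazole, CH2Cl2, −20 °C) should give the conjugated enone F2. Under the conditions of step 8, F2 enolises through its γ-hydrogen and comes back to the route at 15.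

2. Step 10. The bromonium ion may be opened with poor regioselectivity (five-membered ether by attack at CH, or bromination of the isopropenyl group), or the tertiary cation may fragment before the four-membered ring closes. Fallback: setting out from 15, intermolecular bromohydrin formation (NBS, H2O/THF, 0 °C; bromonium on the face anti to the acetal carbon, water at the tertiary carbon) should give the bromohydrin F3. Acetal hydrolysis (PPTS, aqueous acetone) gives the hydroxy lactol F4. Dehydrative acetalisation at the anomeric carbon (Ph2SO, Tf2O, 2,4,6-tri-tert-butylpyrimidine, CH2Cl2, −60 → −20 °C) then closes the oxetane and comes back to the route at 17.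

3. Step 8. The ketone, flanked by the gem-dimethyl carbon, may resist the bulky bromophosphonium reagent, or the methyl acetal may be cleaved by it. Fallback: setting out from 14, kinetic enolisation and triflation (KN(SiMe3)2, PhNTf2, THF, −78 °C) gives the dienyl triflate F5. Stannylation (Pd(PPh3)4 cat., Me3SnSnMe3, LiCl, THF, 60 °C) gives the dienylstannane F6. Bromodestannylation (NBS, CH2Cl2, −78 °C) comes back to the route at 15.

Further compounds
F1 | step 6 | (3R)-1-methoxy-6,6,10-trimethyl-3-(prop-1-en-2-yl)-2-oxaspiro[4.5]dec-8-ene (spiro centre as in 14; C1 and C10 epimers) | C=C(C)[C@H]1C[C@@]2(C(OC)O1)C(C)C=CCC2(C)C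
F2 | step 6 | (3R)-1-methoxy-6,6,10-trimethyl-3-(prop-1-en-2-yl)-2-oxaspiro[4.5]dec-8-en-7-one (spiro centre as in 14; C1 and C10 epimers) | C=C(C)[C@H]1C[C@@]2(C(OC)O1)C(C)C=CC(=O)C2(C)C
F3 | step 10 | (3R)-7,9-dibromo-1-methoxy-6,6,10-trimethyl-3-(prop-1-en-2-yl)-2-oxaspiro[4.5]dec-7-en-10-ol (10-OH cis to the acetal carbon, 9-Br trans to 10-OH) | C=C(C)[C@H]1C[C@@]2(C(OC)O1)[C@](C)(O)[C@@H](Br)C=C(Br)C2(C)C
F4 | step 10 | (3R)-7,9-dibromo-6,6,10-trimethyl-3-(prop-1-en-2-yl)-2-oxaspiro[4.5]dec-7-ene-1,10-diol (same relative configuration as F3) | C=C(C)[C@H]1C[C@@]2(C(O)O1)[C@](C)(O)[C@@H](Br)C=C(Br)C2(C)C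
F5 | step 8 | (3R,5R)-1-methoxy-6,6,10-trimethyl-3-(prop-1-en-2-yl)-2-oxaspiro[4.5]deca-7,9-dien-7-yl trifluoromethanesulfonate | C=C(C)[C@H]1C[C@@]2(C(OC)O1)C(C)=CC=C(OS(=O)(=O)C(F)(F)F)C2(C)C
F6 | step 8 | [(3R,5R)-1-methoxy-6,6,10-trimethyl-3-(prop-1-en-2-yl)-2-oxaspiro[4.5]deca-7,9-dien-7-yl]trimethylstannane | C=C(C)[C@H]1C[C@@]2(C(OC)O1)C(C)=CC=C([Sn](C)(C)C)C2(C)C
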